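## The problem

Target 22 is a chroman of the δ-tocotrienol type: ring A (C4a, C5, C6, C7, C8, C8a) carries O1 on C8a, OMe on C6, CH3 on C8 and H on C5 and C7, and ring B (O1, C2, C3, C4, C4a, C8a) holds the only stereocentre, C2 (R), which bears O1, CH3, C3 and a nine-carbon chain numbered C1' to C9' outward from C2 (C9' is the carboxyl carbon). C2 is a tertiary ether carbon whose two methylene arms (C3–C4 and C1'–C2') first differ three bonds away, so no other stereocentre can control it and an enantioselective closure would have to tell CH3 from CH2 at a distance. Any closure of the O1–C2 bond through a tertiary cation would racemise it, so the safest plan never makes or breaks a bond at C2. The chain holds two trisubstituted alkenes of opposite sense, C3'=C4' (6E of the acid) and C7'=C8' (2Z, conjugated to the acid); the Z acid is the less stable isomer, cannot come from oxidation of a terminal methyl group (which gives E), and must be made late, under kinetic control and mildly. Ring A is an electron-rich hydroquinone diether with a 1,2,3,5 substitution pattern; the aryl tert-alkyl ether and the 1,5-diene do not survive strong acid (ionisation at C2, cation–olefin cyclisation), and a free 6-hydroxyl would not survive strong oxidants. The enabling feature is that O1 on C8a and the oxygen on C6 are para on ring A, while O1 is also the oxygen on C2: a 4-alkoxyphenol is exactly what the benzannulation of an alkoxy(alkenyl)carbene complex with an alkyne and CO gives, the alkoxy oxygen becoming O1 and the CO oxygen the C6 oxygen. In addition, C2 with its oxygen, its methyl group, a two-carbon arm and a 4-methylpent-3-enyl arm is the carbinol carbon of (R)-linalool.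

## Retrosynthesis

**C7'=C8', the 2Z alkene of the acid (22 ⇐ 20 ⇐ 19).** The Z-enoate is cut at its double bond to aldehyde 19 and a propanoate phosphonate. Oxidation of a terminal methyl group would give the E acid. A Z-selective Horner–Wadsworth–Emmons reaction under kinetic control sets the geometry in the step that forms the bond, and only a mild ester hydrolysis follows.

**C5'–C6' (19 ⇐ 17 ⇐ 16 ⇐ 15 ⇐ 14).** C6' and C7' come from acetonitrile, joined to the allylic bromide 16 at C5'. This cut is preferred over an olefination at C3'=C4' because the E geometry is then not made at all: C5' is the (E)-methyl group of the Me2C=CH terminus of 14, oxidised selectively. The precursor 14 therefore carries only the 4-methylpent-3-enyl group of linalool.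

**Rings A and B (14 ⇐ 13 ⇐ 11 ⇐ 9 + 4).** After removal of the O-methyl group, chromanol 13 is cut at three ring A bonds (C4a–C8a, C5–C6, C6–C7) and at the carbene C–O bond (C8a–O1). Alkynol 4 supplies O1, C2, C3, C4, C4a and C5; the isopropenyl acylchromate 9 supplies C8a, C8 with its methyl group, and C7; one CO ligand supplies C6 and its oxygen. The neighbouring cuts are weaker. Cutting O1–C2 requires enantioselective catalysis at a centre with near-identical arms. Cutting O1–C8a and C4–C4a onto a purchased arene requires a 1,2,3,5-substituted dihaloarene and two palladium couplings, and it is kept as the fallback. The forward reaction must transfer the carbene carbon to a tertiary hydroxyl and then close both rings; no bond to C2 is involved, and the precursors are acyclic and contain no ring A.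

**Alkyne (4 ⇐ 3 ⇐ 1).** The alkyne is cut to lactol 3 and a one-carbon diazo reagent (C5). Lactol 3 is cut at C4–C4a to (R)-linalool 1 and CO. Hydroformylation of the vinyl group is linear-selective because the neighbouring carbon is quaternary. This is shorter than hydroboration, activation and acetylide displacement, and the C–O bond of linalool is never touched.

**Acylchromate (9 ⇐ 5 + 6).** 9 comes from 2-bromopropene 5 and Cr(CO)6 6. Of the six ring A carbons, three are carbon monoxide (C4a, C6, C8a), one is the diazo carbon (C5) and two come from 2-bromopropene (C7, C8).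

## Roads not taken

Alternative 1: The most obvious cut is in the side chain, at C1'–C2'. An enantiopure chroman building block, sulfone A1, is deprotonated and alkylated with the allylic bromide A2; reductive desulfonylation and ester hydrolysis follow. The chosen plan is better for three reasons. A1 needs its own asymmetric synthesis of C2 (resolution or an enantioselective cyclisation over several steps). A2 needs both alkene geometries built separately. The reductive removal of the sulfone is not compatible with the Z-enoate, so the chain end would have to be finished afterwards anyway. The stereocentre, ring A and the chain are solved one after another, at about twice the step count.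

Alternative 2: Cut O1–C2 and close ring B enantioselectively from an achiral phenol, A3, by protonation of its C10=C11 alkene with a confined chiral Brønsted acid (the biomimetic cyclisation). The chosen plan is better because the acid would have to protonate C10=C11 and not the equally basic C6=C7 alkene, whose C6 cation is set up for six-membered cation–olefin closure onto C11. The catalyst must also distinguish CH3 from CH2 at the C10 cation. A3 itself needs a regioselective ortho C-allylation of a phenol with a triene ester of defined E,E,Z geometry.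

Alternative 3: Make ring A from a 2-pyrone. Cut C4a–C8a and C7–C8; the forward step is an intramolecular Diels–Alder reaction of the pyrone ynol ether A4 with loss of CO2, which would give 14 directly. The chosen plan is better for two reasons. A tert-alkyl alkynyl ether fragments by a retro-ene reaction to a ketene and an alkene below the temperature a pyrone/alkyne cycloaddition needs. The 4-methoxy group makes the pyrone a poorer acceptor for the electron-rich ynol ether, so the cycloaddition would need still more forcing conditions. The carbene route has neither problem: the alkyne is unactivated and stable, and the annulation runs at about 50 °C.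

Key step: step 4

Assumption: (R)-(−)-linalool of high enantiomeric purity is taken as commercial. Its purity is carried unchanged to 22 because no bond to the carbinol carbon is made or broken.

## Route

Step 1
Reactants: 1 (R)-linalool
Product: 3 (5R)-5-methyl-5-(4-methylpent-3-en-1-yl)oxolan-2-ol (both lactol epimers), via hydroxy aldehyde 2 (not isolated)
Conditions: Rh(acac)(CO)2 (0.5 mol %), PPh3, CO/H2 (1:1, 20 bar), toluene, 60 °C
Reagents that add atoms: carbon monoxide, [C-]#[O+]
Why: Rh-catalysed hydroformylation; only the monosubstituted vinyl group reacts, the quaternary carbinol carbon forces the linear aldehyde 2, which closes to lactol 3; the C–O bond at the stereocentre is untouched, so (R) is retained.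

Step 2
Reactants: 3 (5R)-5-methyl-5-(4-methylpent-3-en-1-yl)oxolan-2-ol
Product: 4 (5R)-5,9-dimethyldec-8-en-1-yn-5-ol
Conditions: dimethyl (1-diazo-2-oxopropyl)phosphonate, K2CO3, MeOH, 0 °C → rt
Reagents that add atoms: dimethyl (1-diazo-2-oxopropyl)phosphonate, CC(=O)C(=[N+]=[N-])P(=O)(OC)OC
Why: Ohira–Bestmann (Seyferth–Gilbert) homologation; lactol 3 reacts through its ring-opened tautomer, the hydroxy aldehyde 2 already met in step 1, with which it stands in equilibrium, so both lactol epimers converge on one alkyne. The tertiary alcohol is inert, and the diazo carbon becomes the terminal alkyne carbon (later C5).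

Step 3
Reactants: 5 2-bromopropene; 6 chromium hexacarbonyl, Cr(CO)6
Product: 9 tetramethylammonium pentacarbonyl(2-methyl-1-oxidoprop-2-en-1-ylidene)chromate, via isopropenyllithium 7 (not isolated), via lithium acylchromate 8 (not isolated)
Conditions: t-BuLi (2 equiv), Et2O, −78 °C; Cr(CO)6, −78 °C → rt; Me4NBr, H2O
Reagents that add atoms: tetramethylammonium bromide, C[N+](C)(C)C.[Br-]
Why: Fischer acylmetalate synthesis: Br/Li exchange, addition of the alkenyllithium to a CO ligand, and cation exchange to the storable tetramethylammonium salt.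

Step 4
Reactants: 9 tetramethylammonium pentacarbonyl(2-methyl-1-oxidoprop-2-en-1-ylidene)chromate; 4 (5R)-5,9-dimethyldec-8-en-1-yn-5-ol
Product: 13 (2R)-2,8-dimethyl-2-(4-methylpent-3-en-1-yl)-3,4-dihydro-2H-chromen-6-ol, via acetoxycarbene complex 10 (not isolated), via alkoxycarbene complex 11 (not isolated), via tricarbonylchromium arene complex 12 (not isolated)
Conditions: 9 (1.5 equiv), AcBr, CH2Cl2, −40 °C; 4, −40 → 0 °C; cold filtration, THF (0.005 M), 50 °C; air, MeCN, rt
Reagents that add atoms: none
Why: Proposed new method: O-acetylation of 9 gives acetoxycarbene 10, whose carbene carbon is as electrophilic as an acyl halide carbon; the tertiary hydroxyl of 4 adds there and acetate leaves (addition–elimination), giving 11 with the C2–O bond of the alcohol untouched, so (R) is carried over; the closest known reaction is this alcoholysis with primary and secondary alcohols, and the new element is the tertiary alcohol. On warming, 11 loses one CO and the tethered alkyne inserts into the Cr=C bond, so that C4a bonds to the carbene carbon C8a and ring B closes in the 6-exo-dig mode; the three-carbon tether through O1 allows no other regiochemistry and fixes the cis geometry of the new vinylcarbene. CO insertion gives a dienylketene, and 6π-electrocyclisation onto the isopropenyl CH2 (C6–C7 bond) closes ring A; tautomerisation gives the phenol as its Cr(CO)3 complex 12, which air demetalates. This second stage is the Dötz benzannulation in its known intramolecular form, with the alkyne tethered through the carbene oxygen. The mechanism places every ring A substituent: C6–OH from CO para to O1, the 8-methyl from the isopropenyl group, H at C5 and C7. No stereocentre is created, and the planar chirality of 12 is lost on demetalation. The step needs phenol formation over cyclopentannulation and intra- over intermolecular insertion; an alkenyl carbene on chromium in THF and high dilution secure both, and the trisubstituted alkene is a far poorer ligand than the alkyne.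

Step 5
Reactants: 13 (2R)-2,8-dimethyl-2-(4-methylpent-3-en-1-yl)-3,4-dihydro-2H-chromen-6-ol
Product: 14 (2R)-6-methoxy-2,8-dimethyl-2-(4-methylpent-3-en-1-yl)-3,4-dihydro-2H-chromene
Conditions: MeI, K2CO3, acetone, reflux
Reagents that add atoms: iodomethane, CI
Why: Williamson O-methylation of the phenol; it also protects ring A from oxidation in the next step.

Step 6
Reactants: 14 (2R)-6-methoxy-2,8-dimethyl-2-(4-methylpent-3-en-1-yl)-3,4-dihydro-2H-chromene
Product: 15 (2E)-5-[(2R)-6-methoxy-2,8-dimethyl-3,4-dihydro-2H-chromen-2-yl]-2-methylpent-2-en-1-ol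
Conditions: SeO2 (cat.), t-BuOOH, salicylic acid (cat.), CH2Cl2, 0 °C → rt
Reagents that add atoms: selenium dioxide (oxygen carrier), O=[Se]=O; tert-butyl hydroperoxide (terminal oxidant), CC(C)(C)OO
Why: Catalytic SeO2 allylic oxidation (ene reaction, then [2,3]-sigmatropic shift) places oxygen on the (E)-methyl group of the Me2C=CH terminus and so fixes the 6E geometry of the target.

Step 7
Reactants: 15 (2E)-5-[(2R)-6-methoxy-2,8-dimethyl-3,4-dihydro-2H-chromen-2-yl]-2-methylpent-2-en-1-ol
Product: 16 (2R)-2-[(3E)-5-bromo-4-methylpent-3-en-1-yl]-6-methoxy-2,8-dimethyl-3,4-dihydro-2H-chromene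
Conditions: CBr4, PPh3, CH2Cl2, 0 °C
Reagents that add atoms: carbon tetrabromide, BrC(Br)(Br)Br
Why: Appel reaction of a primary allylic alcohol; neutral conditions leave the alkene geometry and the aryl ether unchanged.

Step 8
Reactants: 16 (2R)-2-[(3E)-5-bromo-4-methylpent-3-en-1-yl]-6-methoxy-2,8-dimethyl-3,4-dihydro-2H-chromene
Product: 17 (4E)-7-[(2R)-6-methoxy-2,8-dimethyl-3,4-dihydro-2H-chromen-2-yl]-4-methylhept-4-enenitrile
Conditions: MeCN (excess), n-BuLi, THF, −78 °C; then 16, −78 → −40 °C
Reagents that add atoms: acetonitrile, CC#N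
Why: SN2 alkylation of lithioacetonitrile at the primary allylic carbon; an excess of the nucleophile at low temperature suppresses double alkylation.

Step 9
Reactants: 17 (4E)-7-[(2R)-6-methoxy-2,8-dimethyl-3,4-dihydro-2H-chromen-2-yl]-4-methylhept-4-enenitrile
Product: 19 (4E)-7-[(2R)-6-methoxy-2,8-dimethyl-3,4-dihydro-2H-chromen-2-yl]-4-methylhept-4-enal, via aluminium aldimine 18 (not isolated)
Conditions: i-Bu2AlH, CH2Cl2, −78 °C; aq. potassium sodium tartrate
Reagents that add atoms: water, O
Why: Partial reduction of the nitrile stops at the N-aluminated aldimine 18, which is hydrolysed to the aldehyde on work-up.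

Step 10
Reactants: 19 (4E)-7-[(2R)-6-methoxy-2,8-dimethyl-3,4-dihydro-2H-chromen-2-yl]-4-methylhept-4-enal
Product: 20 methyl (2Z,6E)-9-[(2R)-6-methoxy-2,8-dimethyl-3,4-dihydro-2H-chromen-2-yl]-2,6-dimethylnona-2,6-dienoate
Conditions: methyl 2-[bis(2,2,2-trifluoroethoxy)phosphoryl]propanoate, KN(SiMe3)2, 18-crown-6, THF, −78 °C
Reagents that add atoms: methyl 2-[bis(2,2,2-trifluoroethoxy)phosphoryl]propanoate, COC(=O)C(C)P(=O)(OCC(F)(F)F)OCC(F)(F)F
Why: Still–Gennari olefination; the electron-poor phosphonate and the crown-ether-separated potassium ion make elimination faster than adduct equilibration, so the kinetic Z-trisubstituted enoate forms.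

Step 11
Reactants: 20 methyl (2Z,6E)-9-[(2R)-6-methoxy-2,8-dimethyl-3,4-dihydro-2H-chromen-2-yl]-2,6-dimethylnona-2,6-dienoate
Product: 22 (2Z,6E)-9-[(2R)-6-methoxy-2,8-dimethyl-3,4-dihydro-2H-chromen-2-yl]-2,6-dimethylnona-2,6-dienoic acid, via lithium carboxylate 21 (not isolated)
Conditions: LiOH, THF/MeOH/H2O, rt → 40 °C; aq. HCl to pH 3
Reagents that add atoms: lithium hydroxide, [Li+].[OH-]
Why: Saponification of the methyl ester under mild conditions; hydroxide attacks the acyl carbon, and neither the Z-alkene, the aryl ether nor C2 is affected.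

## Compound list

1 | (R)-linalool, (3R)-3,7-dimethylocta-1,6-dien-3-ol | C=C[C@](C)(O)CCC=C(C)C | starting material
2 | (4R)-4-hydroxy-4,8-dimethylnon-7-enal | O=CCC[C@](C)(O)CCC=C(C)C | intermediate
3 | (5R)-5-methyl-5-(4-methylpent-3-en-1-yl)oxolan-2-ol (both lactol epimers) | OC1CC[C@@](C)(CCC=C(C)C)O1 | intermediate
4 | (5R)-5,9-dimethyldec-8-en-1-yn-5-ol | C#CCC[C@](C)(O)CCC=C(C)C | intermediate
5 | 2-bromopropene | C=C(C)Br | starting material
6 | chromium hexacarbonyl | [Cr](=C=O)(=C=O)(=C=O)(=C=O)(=C=O)=C=O | starting material
7 | isopropenyllithium | [Li]C(C)=C | intermediate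
8 | lithium pentacarbonyl(2-methyl-1-oxidoprop-2-en-1-ylidene)chromate | [Li+].[O-]C(C(C)=C)=[Cr](=C=O)(=C=O)(=C=O)(=C=O)=C=O | intermediate
9 | tetramethylammonium pentacarbonyl(2-methyl-1-oxidoprop-2-en-1-ylidene)chromate | C[N+](C)(C)C.[O-]C(C(C)=C)=[Cr](=C=O)(=C=O)(=C=O)(=C=O)=C=O | intermediate
10 | pentacarbonyl[1-(acetyloxy)-2-methylprop-2-en-1-ylidene]chromium | CC(=O)OC(C(C)=C)=[Cr](=C=O)(=C=O)(=C=O)(=C=O)=C=O | intermediate
11 | pentacarbonyl{1-[(5R)-5,9-dimethyldec-8-en-1-yn-5-yl]oxy-2-methylprop-2-en-1-ylidene}chromium | C#CCC[C@@](C)(CCC=C(C)C)OC(C(C)=C)=[Cr](=C=O)(=C=O)(=C=O)(=C=O)=C=O | intermediate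
12 | tricarbonyl[η6-(2R)-2,8-dimethyl-2-(4-methylpent-3-en-1-yl)-3,4-dihydro-2H-chromen-6-ol]chromium (ring A bound to Cr, either face; the η6 bond is written as a dot) | Oc1cc(C)c2c(c1)CC[C@@](C)(CCC=C(C)C)O2.[Cr](=C=O)(=C=O)=C=O | intermediate
13 | (2R)-2,8-dimethyl-2-(4-methylpent-3-en-1-yl)-3,4-dihydro-2H-chromen-6-ol | Oc1cc(C)c2c(c1)CC[C@@](C)(CCC=C(C)C)O2 | intermediate
14 | (2R)-6-methoxy-2,8-dimethyl-2-(4-methylpent-3-en-1-yl)-3,4-dihydro-2H-chromene | COc1cc(C)c2c(c1)CC[C@@](C)(CCC=C(C)C)O2 | intermediate
15 | (2E)-5-[(2R)-6-methoxy-2,8-dimethyl-3,4-dihydro-2H-chromen-2-yl]-2-methylpent-2-en-1-ol | COc1cc(C)c2c(c1)CC[C@@](C)(CC/C=C(\C)CO)O2 | intermediate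
16 | (2R)-2-[(3E)-5-bromo-4-methylpent-3-en-1-yl]-6-methoxy-2,8-dimethyl-3,4-dihydro-2H-chromene | COc1cc(C)c2c(c1)CC[C@@](C)(CC/C=C(\C)CBr)O2 | intermediate
17 | (4E)-7-[(2R)-6-methoxy-2,8-dimethyl-3,4-dihydro-2H-chromen-2-yl]-4-methylhept-4-enenitrile | COc1cc(C)c2c(c1)CC[C@@](C)(CC/C=C(\C)CCC#N)O2 | intermediate
18 | N-(diisobutylalumino) aldimine of 19 | COc1cc(C)c2c(c1)CC[C@@](C)(CC/C=C(\C)CCC=N[Al](CC(C)C)CC(C)C)O2 | intermediate
19 | (4E)-7-[(2R)-6-methoxy-2,8-dimethyl-3,4-dihydro-2H-chromen-2-yl]-4-methylhept-4-enal | COc1cc(C)c2c(c1)CC[C@@](C)(CC/C=C(\C)CCC=O)O2 | intermediate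
20 | methyl (2Z,6E)-9-[(2R)-6-methoxy-2,8-dimethyl-3,4-dihydro-2H-chromen-2-yl]-2,6-dimethylnona-2,6-dienoate | COc1cc(C)c2c(c1)CC[C@@](C)(CC/C=C(\C)CC/C=C(/C)C(=O)OC)O2 | intermediate
21 | lithium (2Z,6E)-9-[(2R)-6-methoxy-2,8-dimethyl-3,4-dihydro-2H-chromen-2-yl]-2,6-dimethylnona-2,6-dienoate | [Li+].COc1cc(C)c2c(c1)CC[C@@](C)(CC/C=C(\C)CC/C=C(/C)C(=O)[O-])O2 | intermediate
22 | (2Z,6E)-9-[(2R)-6-methoxy-2,8-dimethyl-3,4-dihydro-2H-chromen-2-yl]-2,6-dimethylnona-2,6-dienoic acid | COc1cc(C)c2c(c1)CC[C@@](C)(CC/C=C(\C)CC/C=C(/C)C(=O)O)O2 | target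

## Step count and risk

Total: 11 steps. Longest linear sequence: 10 steps (steps 1, 2, 4–11 from 1); step 3 is a one-step side branch.

**Step 4 (key step, proposed new method).** Three things are most likely to go wrong.
- Carbene transfer to the hindered tertiary hydroxyl may be slow. The thermally labile acetoxycarbene may then decompose, or the alcohol may be acetylated instead, or it may add in conjugate fashion to the isopropenyl terminus.
- The tert-alkoxycarbene, once formed, may lose the alkyl group by elimination before the alkyne inserts.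
- After alkyne insertion, ring closure without CO insertion (cyclopentannulation) or intermolecular oligomerisation may compete.

Fallback (known chemistry, from 1 back to 14): commercial 4-methoxy-2-methylaniline is iodinated ortho to nitrogen (I2, NaHCO3) to give 2-iodo-4-methoxy-6-methylaniline F1, and a Sandmeyer reaction (NaNO2, HBr, CuBr) gives 2-bromo-1-iodo-5-methoxy-3-methylbenzene F2. Linalool 1 is hydroborated at the vinyl group with 9-BBN to the borane F3, which is coupled without isolation at the C–I bond of F2 (Suzuki–Miyaura, PdCl2(dppf), K3PO4) to give the bromo alcohol F4. Intramolecular palladium-catalysed aryl ether formation of the Buchwald–Hartwig type (Pd(OAc)2, 2-(di-tert-butylphosphino)-1,1'-binaphthyl, Cs2CO3, toluene, 80 °C) closes ring B and gives 14 directly.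

**Step 2.** Ring opening of the 5,5-disubstituted lactol may be slow, so the diazophosphonate is consumed by methanolysis before it meets the open-chain aldehyde; base-mediated self-condensation of that aldehyde is a second loss.

Fallback (from 1 back to 4): hydroboration of 1 with 9-BBN and oxidation (NaOH, H2O2) gives the diol F5. Selective iodination of the primary hydroxyl (I2, PPh3, imidazole) gives the iodo alcohol F6. Displacement with an excess of LiC≡CSiMe3 in THF/DMPU at low temperature gives the silyl alkyne F7; the lithium alkoxide formed first closes a four-membered ring only slowly. K2CO3 in MeOH then removes the silyl group to give 4.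

**Step 6.** Over-oxidation to the enal may run alongside incomplete conversion. Competing oxidation at the allylic CH2 or attack on the electron-rich ring A is also possible.

Fallback (from 14 back to 19, bypassing steps 6–9): epoxidation of 14 with mCPBA gives the epoxide F8 as an inconsequential epimer mixture. Isomerisation with Al(OiPr)3 in hot toluene opens it to the isopropenyl carbinol F9. Johnson–Claisen rearrangement (triethyl orthoacetate, cat. propanoic acid, 140 °C) removes the carbinol centre and sets the E alkene through a chair transition state, giving ester F10. Reduction with i-Bu2AlH at −78 °C gives 19.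

**Step 10.** Z-selectivity may erode if the adduct equilibrates (counter-ion not fully sequestered, temperature rise), and the E and Z esters may be hard to separate.

Fallback (from 19 back to 22, bypassing step 11): a Wittig reaction by way of the β-oxido ylide. Ethylidenetriphenylphosphorane adds to 19 at −78 °C, the betaine is deprotonated with n-BuLi, and the β-oxido ylide is trapped with formaldehyde, which places CH2OH cis to the chain and gives the Z allylic alcohol F11. Oxidation with MnO2 gives the Z-enal F12, and NaClO2 (NaH2PO4, 2-methyl-2-butene) gives 22.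

## Further compounds

F1 | step 4 | 2-iodo-4-methoxy-6-methylaniline | COc1cc(C)c(N)c(I)c1
F2 | step 4 | 2-bromo-1-iodo-5-methoxy-3-methylbenzene | COc1cc(C)c(Br)c(I)c1
F3 | step 4 | (3S)-1-(9-borabicyclo[3.3.1]nonan-9-yl)-3,7-dimethyloct-6-en-3-ol (same centre as in 1; the descriptor changes by the sequence rule only) | C[C@@](O)(CCC=C(C)C)CCB1C2CCCC1CCC2
F4 | step 4 | (3R)-1-(2-bromo-5-methoxy-3-methylphenyl)-3,7-dimethyloct-6-en-3-ol | COc1cc(C)c(Br)c(CC[C@](C)(O)CCC=C(C)C)c1
F5 | step 2 | (3R)-3,7-dimethyloct-6-ene-1,3-diol | OCC[C@](C)(O)CCC=C(C)C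
F6 | step 2 | (3R)-1-iodo-3,7-dimethyloct-6-en-3-ol | ICC[C@](C)(O)CCC=C(C)C
F7 | step 2 | (5R)-5,9-dimethyl-1-(trimethylsilyl)dec-8-en-1-yn-5-ol | C[Si](C)(C)C#CCC[C@](C)(O)CCC=C(C)C
F8 | step 6 | (2S)-2-[2-(3,3-dimethyloxiran-2-yl)ethyl]-6-methoxy-2,8-dimethyl-3,4-dihydro-2H-chromene (both epoxide epimers; same C2 centre as in 14, the descriptor changes by the sequence rule only) | COc1cc(C)c2c(c1)CC[C@@](C)(CCC1OC1(C)C)O2
F9 | step 6 | 5-[(2S)-6-methoxy-2,8-dimethyl-3,4-dihydro-2H-chromen-2-yl]-2-methylpent-1-en-3-ol (both carbinol epimers; same C2 centre as in 14) | COc1cc(C)c2c(c1)CC[C@@](C)(CCC(O)C(C)=C)O2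
F10 | step 6 | ethyl (4E)-7-[(2R)-6-methoxy-2,8-dimethyl-3,4-dihydro-2H-chromen-2-yl]-4-methylhept-4-enoate | COc1cc(C)c2c(c1)CC[C@@](C)(CC/C=C(\C)CCC(=O)OCC)O2
F11 | step 10 | (2Z,6E)-9-[(2R)-6-methoxy-2,8-dimethyl-3,4-dihydro-2H-chromen-2-yl]-2,6-dimethylnona-2,6-dien-1-ol | COc1cc(C)c2c(c1)CC[C@@](C)(CC/C=C(\C)CC/C=C(/C)CO)O2
F12 | step 10 | (2Z,6E)-9-[(2R)-6-methoxy-2,8-dimethyl-3,4-dihydro-2H-chromen-2-yl]-2,6-dimethylnona-2,6-dienal | COc1cc(C)c2c(c1)CC[C@@](C)(CC/C=C(\C)CC/C=C(/C)C=O)O2
A1 | alternative 1 | (2S)-6-methoxy-2,8-dimethyl-2-[(phenylsulfonyl)methyl]-3,4-dihydro-2H-chromene | COc1cc(C)c2c(c1)CC[C@@](C)(CS(=O)(=O)c1ccccc1)O2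
A2 | alternative 1 | methyl (2Z,6E)-8-bromo-2,6-dimethylocta-2,6-dienoate | COC(=O)/C(C)=C\CC/C(C)=C/CBr
A3 | alternative 2 | methyl (2Z,6E,10E)-12-(2-hydroxy-5-methoxy-3-methylphenyl)-2,6,10-trimethyldodeca-2,6,10-trienoate | COC(=O)/C(C)=C\CC/C(C)=C/CC/C(C)=C/Cc1cc(OC)cc(C)c1O
A4 | alternative 3 | 6-[(3R)-3,7-dimethyl-3-(prop-1-yn-1-yloxy)oct-6-en-1-yl]-4-methoxy-2H-pyran-2-one | COC1=CC(=O)OC(CC[C@@](C)(CCC=C(C)C)OC#CC)=C1
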